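The route rests on cutting the bond between C2 of the pyridone ring and C1' of the side chain. The chain then comes from palmitic acid and the bicycle from 4-methoxyquinoline. The key step is a silver-catalysed decarboxylative Minisci alkylation. In one operation it converts the acid into the pentadecyl radical and replaces the C2–H bond next to protonated N1, without halide or organometallic. It exploits the N1=C2 iminium character of the hetero ring and the oxygen at C4, which blocks the only competing γ position. Its precursor is the aromatic lactim ether, not the quinolone. Iodomethane then transposes methyl from O4 to N1.

Key step: step 1

Remark: the target has no stereocentre and no double-bond geometry, so no stereochemical control is needed. Compounds 1 and 2 are taken as commercial.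

Step 1
Reactants: 1 4-methoxyquinoline; 2 palmitic acid (hexadecanoic acid, used in excess)
Product: 4 4-methoxy-2-pentadecylquinoline, via pentadecyl radical 3 (not isolated)
Conditions: AgNO3 (20 mol%), (NH4)2S2O8 (3 equiv), TFA (1.5 equiv), MeCN/H2O, 75 °C; basic work-up
Reagents that add atoms: none
Why: Decarboxylative Minisci alkylation: peroxydisulfate oxidises Ag(I) to Ag(II), which oxidises the carboxylate of 2, and loss of CO2 leaves the nucleophilic primary radical 3 centred on the former C2 of the acid. Radical 3 adds to C2 of N1-protonated 1, the pyridine-ring position with a large LUMO coefficient that still carries hydrogen, and the adduct radical cation loses the C2 proton and one electron (to peroxydisulfate or Ag(II)) to restore the aromatic quinoline. This reaction type is well established for protonated quinolines and aliphatic carboxylic acids. No ring is closed and no stereocentre is formed. The step needs C2 over C4 selectivity and mono- over dialkylation: the methoxy group occupies C4, the carbocyclic ring is not activated by protonation, and after one alkylation no α or γ C–H remains, so a single regioisomer should result. The excess of 2 compensates for the lower electrophilicity caused by the 4-methoxy donor and for radical lost by dimerisation or hydrogen abstraction.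

Step 2
Reactants: 4 4-methoxy-2-pentadecylquinoline
Product: 6 1-methyl-2-pentadecylquinolin-4(1H)-one, via N-methylquinolinium iodide 5 (not isolated)
Conditions: MeI (5 equiv), MeCN, sealed tube, 120 °C; then venting and evaporation
Reagents that add atoms: iodomethane (MeI), CI
Why: Menshutkin methylation at N1 of the vinylogous imidate should give salt 5, whose O-methyl group iodide then removes by SN2 dealkylation (lactim ether to lactam O-to-N transposition of the Hilbert–Johnson type), driven by formation of the vinylogous amide and loss of volatile MeI.

Compound list
1 | 4-methoxyquinoline | COc1ccnc2ccccc12 | starting material
2 | palmitic acid (hexadecanoic acid) | CCCCCCCCCCCCCCCC(=O)O | starting material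
3 | pentadecyl radical (pentadecan-1-yl), not isolated | CCCCCCCCCCCCCC[CH2] | intermediate
4 | 4-methoxy-2-pentadecylquinoline | CCCCCCCCCCCCCCCc1cc(OC)c2ccccc2n1 | intermediate
5 | 4-methoxy-1-methyl-2-pentadecylquinolinium iodide, not isolated | CCCCCCCCCCCCCCCc1cc(OC)c2ccccc2[n+]1C.[I-] | intermediate
6 | 1-methyl-2-pentadecylquinolin-4(1H)-one | CCCCCCCCCCCCCCCc1cc(=O)c2ccccc2n1C | target

Total step count: 2
Longest linear sequence: 2

Steps most likely to fail (the route has only two steps, so both are ranked):

1. Step 1.
   - **What may go wrong:** The weakly nucleophilic primary radical may add only sluggishly to the donor-substituted quinolinium ion, so that it is lost by dimerisation, over-oxidation or hydrogen abstraction. The sulfate radical anion may abstract hydrogen along the chain, which leads to branched alkylation. The fatty acid may mix poorly with the aqueous oxidant, and the methoxy group may slowly hydrolyse in the hot acid.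
   - **Fallback (polar instead of radical C2 alkylation):** it sets out from 1 and comes back at 4. Oxidation of 1 with mCPBA in CH2Cl2 should give 4-methoxyquinoline 1-oxide F1. Pentadecylmagnesium bromide F2, made from 1-bromopentadecane and magnesium in THF, is then added to C2 of F1 under CuCl catalysis. This gives the bromomagnesium salt of 1-hydroxy-4-methoxy-2-pentadecyl-1,2-dihydroquinoline F3. On warming, F3 rearomatises by elimination across N1–C2 to 4. This is the known deoxygenative C2 alkylation of azine N-oxides with Grignard reagents.

2. Step 2.
   - **What may go wrong:** Quaternisation at N1 may be slow, because N1 is flanked by the C2 chain and the peri C8–H. O-dealkylation of the salt by iodide may also be incomplete, so conversion may stall.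
   - **Fallback (deprotection, then alkylation of the ambident anion, instead of quaternisation and dealkylation):** it sets out from 4 and comes back at 6. O-demethylation of 4 with 48% HBr in AcOH at reflux should give 2-pentadecylquinolin-4(1H)-one F4. F4 is then methylated with MeI and KOH in MeOH. The protic solvent shields the oxygen terminus of the far more nucleophilic anion and should favour attack through N1. Any material methylated on oxygen is 4 itself and can re-enter the route.

Further compounds
F1 | step 1 | 4-methoxyquinoline 1-oxide | COc1cc[n+]([O-])c2ccccc12
F2 | step 1 | pentadecylmagnesium bromide | CCCCCCCCCCCCCCC[Mg]Br
F3 | step 1 | bromomagnesium salt of 1-hydroxy-4-methoxy-2-pentadecyl-1,2-dihydroquinoline (racemic) | CCCCCCCCCCCCCCCC1C=C(OC)c2ccccc2N1O[Mg]Br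
F4 | step 2 | 2-pentadecylquinolin-4(1H)-one | CCCCCCCCCCCCCCCc1cc(=O)c2ccccc2[nH]1
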